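**Retrosynthetic overview**
1. Gibberellin A(65) ⇐ its 15β-hydroxy 20-(phenylsulfonyl) 19,20-lactone 7-[2-(phenylsulfonyl)ethyl] ester: one hydroxide treatment frees the C7 acid, the C19 acid and the C20 aldehyde; the 15β-OH comes from allylic oxidation to the 16-en-15-one and exo-face hydride delivery.
2. The only skeletal bond made is C10–C20: 6-exo closure of a C19-ester-tethered α-thio radical onto a 1(10)-alkene under visible-light photoredox catalysis, which sets the C10 quaternary centre cis to C19.
3. The radical precursor ⇐ the 20-nor-1(10),16-diene-7,19-diacid, whose carboxyls are told apart by acyl-transfer esterification of the accessible C7 carboxyl and O-alkylation of the shielded C19 carboxylate.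
4. The diacid ⇐ gibberellin A(7) by dissolving-metal removal of the 19,10-lactone oxygen and the 3-oxygen.
5. Ring order: rings A, B, C and D and six of the eight stereocentres arrive intact with the starting material; only the bridging 19,20-lactone ring is formed (step 5) and opened again (step 9); C10 and C15 are set by substrate control.

Assumption: gibberellin A(7) (fermentation product, sold neat and in the agrochemical mixture with gibberellin A(4)) is taken as an inexpensive commercial chiral starting material. Gibberellin numbering and the α/β descriptors of the gibberellin literature are used (15β = hydroxyl endo, anti to the C14 bridge). Compounds 9–13 are C20 epimer mixtures, which is immaterial because C20 ends as the aldehyde carbon. The target is drawn as the open aldehyde acid, which equilibrates with its 19,20-lactol.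

**Step 1**
Reactants: 1 gibberellin A(7)
Product: 2 3-O-acetylgibberellin A(7) (3β-acetoxy; lactone, C7 acid and 16-ene unchanged)
Conditions: Ac2O (3 equiv), pyridine, DMAP (5 mol%), CH2Cl2, 0 °C → rt; then THF/H2O, rt
Reagents that add atoms: acetic anhydride, CC(=O)OC(C)=O
Why: DMAP-catalysed O-acylation of the only hydroxyl (the transient C7 mixed anhydride is hydrolysed in the aqueous stage) turns the 3-oxygen into a leaving group without touching any stereocentre.

**Step 2**
Reactants: 2 3-O-acetylgibberellin A(7)
Product: 4 ent-20-norgibberella-1(10),16-diene-7,19-dioic acid, via triene dicarboxylate 3 (not isolated)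
Conditions: Li (8 equiv), NH3(l)/THF, −78 °C; t-BuOH (2 equiv), −78 → −33 °C; solid NH4Cl until colourless, NH3 evaporated; ice-cold 0.5 M HCl to pH 4.5, EtOAc
Reagents that add atoms: none
Why: Birch-type dissolving-metal reduction cleaves an allylic C–O bond (the lactone C10–O or the C3–OAc), the allyl anion expels the other oxygen by β-elimination to give the ring A 1(10),2-diene, and reduction of that diene with protonation at C3 and then at C2 (the less substituted termini) leaves the trisubstituted 1(10)-alkene; the 16-ene and both carboxylates are inert, no other stereocentre is touched, and the work-up stays at pH 4.5 and 0 °C because stronger acid would relactonise the 19-acid onto C10.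

**Step 3**
Reactants: 4 ent-20-norgibberella-1(10),16-diene-7,19-dioic acid; 5 2-(phenylsulfonyl)ethanol
Product: 6 7-[2-(phenylsulfonyl)ethyl] hydrogen ent-20-norgibberella-1(10),16-diene-7,19-dioate (C7 ester, free C19 acid)
Conditions: EDC·HCl (1.2 equiv), DMAP (0.2 equiv), 5 (1.5 equiv), CH2Cl2, 0 °C → rt; aqueous work-up
Reagents that add atoms: 2-(phenylsulfonyl)ethanol (5), OCCS(=O)(=O)c1ccccc1
Why: Steglich esterification (carbodiimide/DMAP acyl transfer) engages only the accessible secondary C7 carboxyl, because the axial, neopentyl-type C19 carboxyl on the quaternary C4 is shielded from acyl substitution (the same shielding that makes gibberellin 19-esters resist saponification) and any activated C19 species reverts to the acid on work-up; the sulfone ester cannot be oxidised in step 5 and leaves by β-elimination in step 9.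

**Step 4**
Reactants: 6 7-[2-(phenylsulfonyl)ethyl] hydrogen ent-20-norgibberella-1(10),16-diene-7,19-dioate; 7 chloromethyl phenyl sulfide
Product: 8 19-[(phenylsulfanyl)methyl] 7-[2-(phenylsulfonyl)ethyl] ent-20-norgibberella-1(10),16-diene-7,19-dioate
Conditions: KHCO3 (1.5 equiv), NaI (0.2 equiv), 7 (1.5 equiv), DMF, 40 °C
Reagents that add atoms: chloromethyl phenyl sulfide (7), ClCSc1ccccc1
Why: O-alkylation of the remaining hindered carboxylate (iodide-catalysed bimolecular substitution at the reactive α-thio halide) needs no attack at the shielded C19 carbonyl, and KHCO3 is too weak a base to trigger β-elimination of the sulfonylethyl ester.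

**Step 5**
Reactants: 8 19-[(phenylsulfanyl)methyl] 7-[2-(phenylsulfonyl)ethyl] ent-20-norgibberella-1(10),16-diene-7,19-dioate
Product: 9 ent-20-hydroxy-20-(phenylsulfanyl)gibberell-16-ene-7,19-dioic acid 19,20-lactone 7-[2-(phenylsulfonyl)ethyl] ester (new C10–C20 bond on the α face, cis to C19; C20 epimers)
Conditions: 9-mesityl-3,6-di-tert-butyl-10-phenylacridinium tetrafluoroborate (5 mol%), 2,4,6-triisopropylbenzenethiol (10 mol%), 2,6-lutidine (20 mol%), MeCN (0.01 M), 450 nm LEDs, 40 °C, Ar
Reagents that add atoms: none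
Why: Proposed new method: a redox-neutral photoredox C–H hydroalkylation in which the excited acridinium oxidises the only oxidisable sulfur in the molecule, the aryl sulfide of the C19 (phenylsulfanyl)methyl ester (about +1.6 V against SCE; the C7 ester carries a sulfone, so no C7-tethered radical can form and close onto the β face of C10), 2,6-lutidine removes the acidified S–CH2–O proton, and the resulting α-thio-α-acyloxy radical, held on the α face by the axial C19 carboxyl, closes 6-exo through a chair transition state onto C10 (7-endo closure at C1 would have to bridge C4 and C1 across a boat ring A), so the quaternary C10–C20 bond can only form cis to C19 (natural 10α configuration); the C1 radical takes a hydrogen atom from the thiol, the thiyl radical re-oxidises the acridine radical and the thiolate is reprotonated by lutidinium, and a radical that has not cyclised (for example from the unreactive Z-ester rotamer) is returned to starting ester by the same thiol; the closest known reaction types are photoredox α-C–H functionalisation of thioethers, acridinium/thiol alkene hydrofunctionalisation and tin-mediated α-thio or acetal-tethered (Ueno–Stork) radical cyclisations.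

**Step 6**
Reactants: 9 ent-20-hydroxy-20-(phenylsulfanyl)gibberell-16-ene-7,19-dioic acid 19,20-lactone 7-[2-(phenylsulfonyl)ethyl] ester
Product: 10 ent-20-hydroxy-20-(phenylsulfonyl)gibberell-16-ene-7,19-dioic acid 19,20-lactone 7-[2-(phenylsulfonyl)ethyl] ester
Conditions: KHSO5 (as Oxone, 3 equiv), MeOH/THF/H2O 2:2:1, 0 °C → rt
Reagents that add atoms: potassium peroxymonosulfate, [K+].[O-]S(=O)(=O)OO
Why: Sulfide-to-sulfone oxidation removes the oxidisable sulfur before the selenium step and turns the lactone into a base-labile α-acyloxy sulfone, while the isolated 1,1-disubstituted alkene is inert to peroxymonosulfate without a ketone mediator.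

**Step 7**
Reactants: 10 ent-20-hydroxy-20-(phenylsulfonyl)gibberell-16-ene-7,19-dioic acid 19,20-lactone 7-[2-(phenylsulfonyl)ethyl] ester
Product: 12 15-oxo derivative of 10 (16-en-15-one), via 15α-alcohol 11 (not isolated)
Conditions: SeO2 (0.5 equiv), t-BuOOH (3 equiv, decane), CH2Cl2, rt; then activated MnO2 (20 equiv), rt
Reagents that add atoms: selenium dioxide, O=[Se]=O; tert-butyl hydroperoxide (terminal oxygen source), CC(C)(C)OO
Why: Riley (Sharpless SeO2/t-BuOOH) allylic hydroxylation by ene reaction and [2,3]-sigmatropic shift delivers oxygen to C15 (the only allylic CH2; C13 is a bridgehead) on the exo face, and MnO2 allylic-alcohol oxidation in the same flask gives the enone at once, so that C15 can be reset and the exo alcohol, which sits next to the C7 ester, has no time to lactonise.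

**Step 8**
Reactants: 12 15-oxo derivative of 10 (16-en-15-one)
Product: 13 15β-hydroxy derivative of 10 (hydroxyl endo)
Conditions: NaBH4 (1.2 equiv), CeCl3·7H2O (1.2 equiv), MeOH/THF 1:1, −78 °C, 20 min; aq. NH4Cl
Reagents that add atoms: none
Why: Luche 1,2-reduction of the α-methylene cyclopentanone with hydride arriving on the exo face of the bicyclo[3.2.1]octane (syn to the C14 bridge; the endo face is screened by the axial hydrogen on C11) places the hydroxyl endo, which is the 15β configuration of the target; at −78 °C the sulfone ester and the lactone are untouched.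

**Step 9**
Reactants: 13 15β-hydroxy derivative of 10 (hydroxyl endo)
Product: 14 gibberellin A(65) (15β-hydroxy, C20 aldehyde, 7,19-diacid)
Conditions: LiOH (6 equiv), THF/H2O 3:1, 0 °C → 40 °C; then ice-cold 1 M HCl to pH 3–4
Reagents that add atoms: lithium hydroxide, [Li+].[OH-]; water, O
Why: Hydroxide removes the 2-(phenylsulfonyl)ethyl group by sulfone-assisted β-elimination and opens the sulfonyl-activated lactone by acyl substitution at C19, whereupon the α-hydroxy sulfone alkoxide collapses to the non-enolisable C20 aldehyde with loss of benzenesulfinate; no stereocentre is affected.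

**Compound list**
1 | gibberellin A(7) (ent-3α,10β-dihydroxy-20-norgibberella-1,16-diene-7,19-dioic acid 19,10-lactone) | C=C1[C@@H]2CC[C@H]3[C@]45C=C[C@H](O)[C@@](C)(C(=O)O5)[C@H]4[C@H](C(=O)O)[C@]3(C2)C1 | starting material
2 | 3-O-acetylgibberellin A(7) | C=C1[C@@H]2CC[C@H]3[C@]45C=C[C@H](OC(C)=O)[C@@](C)(C(=O)O5)[C@H]4[C@H](C(=O)O)[C@]3(C2)C1 | intermediate
3 | ent-20-norgibberella-1(10),2,16-triene-7,19-dioic acid (as its dilithium salt in the flask) | C=C1[C@@H]2CC[C@H]3C4=CC=C[C@@](C)(C(=O)O)[C@H]4[C@H](C(=O)O)[C@]3(C2)C1 | intermediate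
4 | ent-20-norgibberella-1(10),16-diene-7,19-dioic acid | C=C1[C@@H]2CC[C@H]3C4=CCC[C@@](C)(C(=O)O)[C@H]4[C@H](C(=O)O)[C@]3(C2)C1 | intermediate
5 | 2-(phenylsulfonyl)ethanol | OCCS(=O)(=O)c1ccccc1 | starting material
6 | 7-[2-(phenylsulfonyl)ethyl] hydrogen ent-20-norgibberella-1(10),16-diene-7,19-dioate | C=C1[C@@H]2CC[C@H]3C4=CCC[C@@](C)(C(=O)O)[C@H]4[C@H](C(=O)OCCS(=O)(=O)c4ccccc4)[C@]3(C2)C1 | intermediate
7 | chloromethyl phenyl sulfide | ClCSc1ccccc1 | starting material
8 | 19-[(phenylsulfanyl)methyl] 7-[2-(phenylsulfonyl)ethyl] ent-20-norgibberella-1(10),16-diene-7,19-dioate | C=C1[C@@H]2CC[C@H]3C4=CCC[C@@](C)(C(=O)OCSc5ccccc5)[C@H]4[C@H](C(=O)OCCS(=O)(=O)c4ccccc4)[C@]3(C2)C1 | intermediate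
9 | ent-20-hydroxy-20-(phenylsulfanyl)gibberell-16-ene-7,19-dioic acid 19,20-lactone 7-[2-(phenylsulfonyl)ethyl] ester (C20 epimers) | C=C1[C@@H]2CC[C@H]3[C@]45CCC[C@@](C)(C(=O)OC5Sc6ccccc6)[C@H]4[C@H](C(=O)OCCS(=O)(=O)c4ccccc4)[C@]3(C2)C1 | intermediate
10 | ent-20-hydroxy-20-(phenylsulfonyl)gibberell-16-ene-7,19-dioic acid 19,20-lactone 7-[2-(phenylsulfonyl)ethyl] ester | C=C1[C@@H]2CC[C@H]3[C@]45CCC[C@@](C)(C(=O)OC5S(=O)(=O)c6ccccc6)[C@H]4[C@H](C(=O)OCCS(=O)(=O)c4ccccc4)[C@]3(C2)C1 | intermediate
11 | 15α-hydroxy derivative of 10 (hydroxyl exo, syn to C14; not isolated) | C=C1[C@@H]2CC[C@H]3[C@]45CCC[C@@](C)(C(=O)OC5S(=O)(=O)c6ccccc6)[C@H]4[C@H](C(=O)OCCS(=O)(=O)c4ccccc4)[C@]3(C2)[C@H]1O | intermediate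
12 | 15-oxo derivative of 10 (16-en-15-one) | C=C1[C@@H]2CC[C@H]3[C@]45CCC[C@@](C)(C(=O)OC5S(=O)(=O)c6ccccc6)[C@H]4[C@H](C(=O)OCCS(=O)(=O)c4ccccc4)[C@]3(C2)C1=O | intermediate
13 | 15β-hydroxy derivative of 10 (hydroxyl endo) | C=C1[C@@H]2CC[C@H]3[C@]45CCC[C@@](C)(C(=O)OC5S(=O)(=O)c6ccccc6)[C@H]4[C@H](C(=O)OCCS(=O)(=O)c4ccccc4)[C@]3(C2)[C@@H]1O | intermediate
14 | gibberellin A(65) | C=C1[C@@H]2CC[C@H]3[C@]4(C=O)CCC[C@@](C)(C(=O)O)[C@H]4[C@H](C(=O)O)[C@]3(C2)[C@@H]1O | target

**Totals**
Total step count: 9. Longest linear sequence: 9.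

**Steps most likely to fail**

Step 2 (double reductive deoxygenation and diene reduction). The diene may be reduced 1,4 to the 1-ene with a C10–H, or the acetate may be lost by acyl cleavage as the alkoxide instead of being eliminated. Fallback, setting out from 1 and returning at 6, which removes the 3-oxygen by a separate radical deoxygenation: gibberellin A(7) itself is reduced with Li/NH3, which cleaves only the allylic lactone and gives 3β-hydroxy-ent-20-norgibberella-1(10),16-diene-7,19-dioic acid F1. Esterification of the C7 carboxyl with 5 (EDC·HCl, DMAP, CH2Cl2) gives the 7-[2-(phenylsulfonyl)ethyl] ester of the 3β-hydroxy diacid F2. The 3-hydroxyl is then converted with O-phenyl chlorothionoformate (pyridine, CH2Cl2) into the 3-O-(phenoxythiocarbonyl) derivative F3, and Barton–McCombie reduction (Bu3SnH, AIBN, toluene, 90 °C) removes the oxygen to give 6.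

Step 5 (the new photoredox cyclisation). The reactive E-ester rotamer may be too scarce, closure may go 7-endo to C1, or the sulfide radical cation may fragment instead of losing a proton. Fallback with known chemistry, setting out from 8 and returning at 9: the S–CH2–O group is chlorinated with N-chlorosuccinimide (CCl4, rt) to the 19-[chloro(phenylsulfanyl)methyl] 7-[2-(phenylsulfonyl)ethyl] diester F4. The same α-thio radical is then generated irreversibly by chlorine abstraction in a classical tin hydride chain (Bu3SnH by syringe pump, AIBN, chlorobenzene, 110 °C), which does not depend on photon flux or reversible hydrogen return, and the higher temperature raises the E-rotamer population. The radical cyclises to 9. If closure at C1 is intrinsic to the substrate, this fallback shares that weakness.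

Step 9 (final unveiling). Hydroxide must attack the shielded C19 carbonyl of the sulfonyl lactone, which may be slow enough for the aldehyde or the allylic alcohol to suffer. Fallback, setting out from 9 and returning at 14, which unveils C20 by acetal hydrolysis instead of acyl substitution: 9 is treated with MeOTf and 2,6-di-tert-butyl-4-methylpyridine in CH2Cl2 and then MeOH (thioglycoside-type activation) to give the 20-methoxy 19,20-lactone 7-[2-(phenylsulfonyl)ethyl] ester F5. SeO2/t-BuOOH gives its 15α-alcohol F6, which is not isolated, and MnO2 gives the 15-oxo-20-methoxy lactone ester F7. Luche reduction gives the 15β-hydroxy-20-methoxy lactone ester F8. Finally DBU in THF removes the sulfonylethyl ester by β-elimination, and 0.5 M HCl in THF/H2O at rt hydrolyses the lactol methyl ether to give 14.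

**Further compounds**
F1 | step 2 | 3β-hydroxy-ent-20-norgibberella-1(10),16-diene-7,19-dioic acid | C=C1[C@@H]2CC[C@H]3C4=CC[C@H](O)[C@@](C)(C(=O)O)[C@H]4[C@H](C(=O)O)[C@]3(C2)C1
F2 | step 2 | 7-[2-(phenylsulfonyl)ethyl] hydrogen 3β-hydroxy-ent-20-norgibberella-1(10),16-diene-7,19-dioate | C=C1[C@@H]2CC[C@H]3C4=CC[C@H](O)[C@@](C)(C(=O)O)[C@H]4[C@H](C(=O)OCCS(=O)(=O)c4ccccc4)[C@]3(C2)C1
F3 | step 2 | 7-[2-(phenylsulfonyl)ethyl] hydrogen 3β-(phenoxythiocarbonyloxy)-ent-20-norgibberella-1(10),16-diene-7,19-dioate | C=C1[C@@H]2CC[C@H]3C4=CC[C@H](OC(=S)Oc5ccccc5)[C@@](C)(C(=O)O)[C@H]4[C@H](C(=O)OCCS(=O)(=O)c4ccccc4)[C@]3(C2)C1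
F4 | step 5 | 19-[chloro(phenylsulfanyl)methyl] 7-[2-(phenylsulfonyl)ethyl] ent-20-norgibberella-1(10),16-diene-7,19-dioate | C=C1[C@@H]2CC[C@H]3C4=CCC[C@@](C)(C(=O)OC(Cl)Sc5ccccc5)[C@H]4[C@H](C(=O)OCCS(=O)(=O)c4ccccc4)[C@]3(C2)C1
F5 | step 9 | ent-20-hydroxy-20-methoxygibberell-16-ene-7,19-dioic acid 19,20-lactone 7-[2-(phenylsulfonyl)ethyl] ester | C=C1[C@@H]2CC[C@H]3[C@]45CCC[C@@](C)(C(=O)OC5OC)[C@H]4[C@H](C(=O)OCCS(=O)(=O)c4ccccc4)[C@]3(C2)C1
F6 | step 9 | 15α-hydroxy-20-methoxy 19,20-lactone 7-[2-(phenylsulfonyl)ethyl] ester | C=C1[C@@H]2CC[C@H]3[C@]45CCC[C@@](C)(C(=O)OC5OC)[C@H]4[C@H](C(=O)OCCS(=O)(=O)c4ccccc4)[C@]3(C2)[C@H]1O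
F7 | step 9 | 15-oxo-20-methoxy 19,20-lactone 7-[2-(phenylsulfonyl)ethyl] ester | C=C1[C@@H]2CC[C@H]3[C@]45CCC[C@@](C)(C(=O)OC5OC)[C@H]4[C@H](C(=O)OCCS(=O)(=O)c4ccccc4)[C@]3(C2)C1=O
F8 | step 9 | 15β-hydroxy-20-methoxy 19,20-lactone 7-[2-(phenylsulfonyl)ethyl] ester | C=C1[C@@H]2CC[C@H]3[C@]45CCC[C@@](C)(C(=O)OC5OC)[C@H]4[C@H](C(=O)OCCS(=O)(=O)c4ccccc4)[C@]3(C2)[C@@H]1O
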